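**Retrosynthetic overview**
1. Vogelin E ⇒ isowighteone (3'-prenylgenistein): the C4''–O bond is made last by an (E)-selective allylic C–H hydroxylation, which also fixes the olefin geometry.
2. Isowighteone ⇒ 3'-bromogenistein + prenyl pinacolboronate (C3'–C1'' Suzuki coupling, no protecting groups).
3. 3'-Bromogenistein ⇒ phloroglucinol + 3-bromo-4-hydroxyphenylacetic acid + one carbon from DMF.
4. Ring order: rings A and B are bought; ring C (the pyranone) is the only ring made, closed in step 1 through the O1–C2 bond.

Assumption: Vogelin E has no stereocentre, so "single enantiomer" is taken to mean the single (E)-olefin isomer drawn (CH2OH trans to the ArCH2 chain; side-chain carbons are C1''–C4'' from the ring).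

**Step 1**
Reactants: 1 phloroglucinol (benzene-1,3,5-triol); 2 3-bromo-4-hydroxyphenylacetic acid
Product: 4 3'-bromogenistein (3-(3-bromo-4-hydroxyphenyl)-5,7-dihydroxy-4H-chromen-4-one), via bromo-deoxybenzoin 3 (not isolated)
Conditions: BF3·OEt2 (neat, as medium), 85 °C, 90 min; then DMF, MsCl, 75 °C, 2 h; aq. NaOAc work-up
Reagents that add atoms: N,N-dimethylformamide, CN(C)C=O (supplies C2)
Why: BF3-mediated Friedel–Crafts C-acylation of phloroglucinol by the arylacetic acid gives deoxybenzoin 3 as its boron chelate, whose methylene is formylated by the DMF/MsCl Vilsmeier reagent, and the ortho-hydroxyl then closes ring C by addition–elimination of dimethylamine (one-pot deoxybenzoin isoflavone synthesis); the aryl bromide and phenols are inert.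

**Step 2**
Reactants: 4 3'-bromogenistein; 5 prenyl pinacolboronate (4,4,5,5-tetramethyl-2-(3-methylbut-2-en-1-yl)-1,3,2-dioxaborolane)
Product: 6 isowighteone (5,7-dihydroxy-3-[4-hydroxy-3-(3-methylbut-2-en-1-yl)phenyl]-4H-chromen-4-one)
Conditions: 5 (2 equiv), (IPent)PdCl2(3-chloropyridine) (3 mol%; IPent = 1,3-bis[2,6-di(pentan-3-yl)phenyl]imidazol-2-ylidene), K3PO4 (5 equiv), THF/H2O, 60 °C
Reagents that add atoms: none
Why: Suzuki–Miyaura allyl–aryl coupling in which the aryl bromide adds oxidatively to zerovalent palladium, the allylboronate transmetalates to a prenyl–palladium species that equilibrates through its η3 form, and the very bulky carbene forces reductive elimination at the unsubstituted terminus to give the linear prenyl arene; the phenols ride through as phenoxides and no acid is present to cyclise the ortho-prenylphenol.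

**Step 3**
Reactants: 6 isowighteone
Product: 9 Vogelin E ((E)-configured 5,7-dihydroxy-3-[4-hydroxy-3-(4-hydroxy-3-methylbut-2-en-1-yl)phenyl]-4H-chromen-4-one), via tris(trimethylsilyl) ether 7 (not isolated), via tetrakis(trimethylsilyl) ether 8 (not isolated)
Conditions: BSA (N,O-bis(trimethylsilyl)acetamide, 5 equiv), CH2Cl2, rt, 1 h; SeO2 (10 mol%), Me3SiOOSiMe3 (1.5 equiv), 0 °C to rt; then K2CO3 (cat.), MeOH, 0 °C
Reagents that add atoms: bis(trimethylsilyl) peroxide, C[Si](C)(C)OO[Si](C)(C)C (source of the new oxygen, delivered through selenium); N,O-bis(trimethylsilyl)acetamide, CC(=N[Si](C)(C)C)O[Si](C)(C)C (silyl groups carried only by 7 and 8, removed before isolation)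
Why: Proposed new method: an aprotic, silyl-buffered selenium-catalysed allylic hydroxylation in which BSA first masks the three phenols (7) and SeO2 is carried as soluble bis(trimethylsilyl) selenite; this tetravalent selenium enophile adds to the electron-rich prenyl olefin in an ene reaction (Se to C2'', hydrogen from a terminal methyl), the resulting allylseleninate undergoes a [2,3]-sigmatropic shift through an envelope transition state with the ArCH2 group pseudo-equatorial, which puts the oxygen on the carbon trans to the chain and so sets the (E)-olefin, the divalent selenium ester is silanolysed and the alcohol is captured as silyl ether 8 (no product selenite ester, hence no over-oxidation to the enal), Me3SiOOSiMe3 returns selenium to the tetravalent state, and methanolysis strips all silyl groups; the closest known reaction type is the Riley allylic oxidation in its catalytic SeO2/tert-butyl hydroperoxide form (ene/[2,3] sequence), which has not been run with a silyl peroxide oxidant and in situ silyl capture.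

**Compound list**
1 | phloroglucinol (benzene-1,3,5-triol) | Oc1cc(O)cc(O)c1 | starting material
2 | 3-bromo-4-hydroxyphenylacetic acid | OC(=O)Cc1ccc(O)c(Br)c1 | starting material
3 | 2-(3-bromo-4-hydroxyphenyl)-1-(2,4,6-trihydroxyphenyl)ethan-1-one (bromo-deoxybenzoin) | O=C(Cc1ccc(O)c(Br)c1)c1c(O)cc(O)cc1O | intermediate (not isolated)
4 | 3'-bromogenistein, 3-(3-bromo-4-hydroxyphenyl)-5,7-dihydroxy-4H-chromen-4-one | O=c1c(-c2ccc(O)c(Br)c2)coc2cc(O)cc(O)c12 | intermediate
5 | prenyl pinacolboronate, 4,4,5,5-tetramethyl-2-(3-methylbut-2-en-1-yl)-1,3,2-dioxaborolane | CC(C)=CCB1OC(C)(C)C(C)(C)O1 | starting material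
6 | isowighteone, 5,7-dihydroxy-3-[4-hydroxy-3-(3-methylbut-2-en-1-yl)phenyl]-4H-chromen-4-one | CC(C)=CCc1cc(-c2coc3cc(O)cc(O)c3c2=O)ccc1O | intermediate
7 | 4',5,7-tris(trimethylsilyl) ether of isowighteone | CC(C)=CCc1cc(-c2coc3cc(O[Si](C)(C)C)cc(O[Si](C)(C)C)c3c2=O)ccc1O[Si](C)(C)C | intermediate (not isolated)
8 | 4',5,7,4''-tetrakis(trimethylsilyl) ether of Vogelin E, (E)-olefin | C/C(=C\Cc1cc(-c2coc3cc(O[Si](C)(C)C)cc(O[Si](C)(C)C)c3c2=O)ccc1O[Si](C)(C)C)CO[Si](C)(C)C | intermediate (not isolated)
9 | Vogelin E, 5,7-dihydroxy-3-[4-hydroxy-3-((E)-4-hydroxy-3-methylbut-2-en-1-yl)phenyl]-4H-chromen-4-one | C/C(=C\Cc1cc(-c2coc3cc(O)cc(O)c3c2=O)ccc1O)CO | target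

**Total step count:** 3. **Longest linear sequence:** 3 (steps 1–3; both coupling partners are purchased).

**Steps most likely to fail, with fallbacks**

Step 3 (the proposed new method). Risks: the silyl selenite may be a sluggish enophile, the product may stay bound to selenium, or a silyl peroxyselenite may epoxidise the olefin. The fallback uses known chemistry, sets out from 6 and returns at 9. Peracetylation (Ac2O, pyridine, DMAP, rt) gives isowighteone triacetate F4. Classical catalytic Riley oxidation (SeO2 0.5 equiv, tert-butyl hydroperoxide, salicylic acid 10 mol%, CH2Cl2, rt) gives the (E)-allylic alcohol triacetate F5, with the minor enal removed by chromatography. K2CO3 in MeOH at 0 °C then cleaves the three aryl acetates to give 9.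

Step 2. Risks: slow oxidative addition next to a phenoxide, protodeboronation of 5, or some branched (reverse-prenyl) product. The fallback sets out from 4 and returns at 6, using a protected substrate and a tin reagent under neutral conditions. MOMCl (2.2 equiv) and iPr2NEt in CH2Cl2 give 3-[3-bromo-4-(methoxymethoxy)phenyl]-5-hydroxy-7-(methoxymethoxy)-4H-chromen-4-one F2, the chelated 5-OH staying free. Stille coupling with tributyl(3-methylbut-2-en-1-yl)stannane (CC(C)=CC[Sn](CCCC)(CCCC)CCCC), Pd(PPh3)4, DMF, 100 °C gives 5-hydroxy-7-(methoxymethoxy)-3-[4-(methoxymethoxy)-3-(3-methylbut-2-en-1-yl)phenyl]-4H-chromen-4-one F3. Brief HCl/MeOH at 40 °C, stopped before chroman formation, removes both acetals to give 6.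

Step 1. Risks: incomplete C-acylation with the brominated acid, or a poor ring closure in the one-pot mode. The fallback sets out from 1 and returns at 3, replacing the acid/BF3 acylation by a stepwise Houben–Hoesch route. Compound 1 and purchased 2-(3-bromo-4-hydroxyphenyl)acetonitrile (N#CCc1ccc(O)c(Br)c1) with ZnCl2 and HCl gas in Et2O at 0 °C give 2-(3-bromo-4-hydroxyphenyl)-1-(2,4,6-trihydroxyphenyl)ethan-1-iminium chloride F1. Hydrolysis in boiling water gives 3, which is isolated and purified, then cyclised separately (BF3·OEt2, DMF, MsCl, 75 °C) to 4.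

**Further compounds**
F1 | step 1 | 2-(3-bromo-4-hydroxyphenyl)-1-(2,4,6-trihydroxyphenyl)ethan-1-iminium chloride | [NH2+]=C(Cc1ccc(O)c(Br)c1)c1c(O)cc(O)cc1O.[Cl-]
F2 | step 2 | 3-[3-bromo-4-(methoxymethoxy)phenyl]-5-hydroxy-7-(methoxymethoxy)-4H-chromen-4-one | COCOc1cc(O)c2c(c1)occ(-c1ccc(OCOC)c(Br)c1)c2=O
F3 | step 2 | 5-hydroxy-7-(methoxymethoxy)-3-[4-(methoxymethoxy)-3-(3-methylbut-2-en-1-yl)phenyl]-4H-chromen-4-one | COCOc1cc(O)c2c(c1)occ(-c1ccc(OCOC)c(CC=C(C)C)c1)c2=O
F4 | step 3 | isowighteone 4',5,7-triacetate | CC(C)=CCc1cc(-c2coc3cc(OC(C)=O)cc(OC(C)=O)c3c2=O)ccc1OC(C)=O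
F5 | step 3 | Vogelin E 4',5,7-triacetate, (E)-olefin, free primary alcohol | C/C(=C\Cc1cc(-c2coc3cc(OC(C)=O)cc(OC(C)=O)c3c2=O)ccc1OC(C)=O)CO
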